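Atom numbers follow the target as a 2-oxaspiro[4.5]deca-6,9-dien-8-one: C1 (side chain), O2, C3 (aryl), C4 (CH2OH), C5 (spiro), C6=C7(OMe)–C8(=O)–C9=C10.

**Plan**
- **Cuts, in retrosynthetic order:** four O–Si bonds; the C9=C10 unsaturation; C5–C10 and C8–C9 together (six-membered ring → 2-methoxycyclobutenone C5–C6=C7–C8 plus a vinyl anion); C5–C6 and C7–C8 (ketene + 1,2-dimethoxyethene); C5–C8 (CO on a C5 radical); O2–C1 (iodoetherification); the C5=C1 alkene (metathesis); C3–C4 (aldol); the side-chain C–OAr bond (Mitsunobu).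
- **Enabling feature:** C8 lies three bonds from C5 along C5–C6=C7(OMe)–C8, so these four atoms form a cyclobutenone once C5 and C8 are joined, and C9–C10 is a vinyl unit. The C1 and C4 substituents are cis on the tetrahydrofuran ring and both flank C5, so they shield one face of C5.
- **Forward order:** chain assembly, then the tetrahydrofuran ring, then the spiro four-membered ring, then four-to-six ring expansion, dehydrogenation and desilylation.
- **Stereochemistry:** C3 and C4 come from an Evans syn aldol. The side-chain carbon comes from (S)-but-3-ene-1,2-diol with Mitsunobu inversion. C1 comes from anti addition to an E-alkene. C5 comes from the face-selective 6π closure of the key step.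

Key step: step 15

Assumption: 20 is used as its E/Z mixture. C5 in 16–18 is drawn as the expected trans isomer, and the uncontrolled centres of the four-membered ring in 23–25 are left open, because C5 is planar in 22 and again in 26.

Step 1
Reactants: 1 vanillin
Product: 2 3-methoxy-4-(triisopropylsilyloxy)benzaldehyde
Conditions: TIPSCl, imidazole, CH2Cl2, 0 °C to rt
Reagents that add atoms: chlorotriisopropylsilane CC(C)[Si](Cl)(C(C)C)C(C)C
Why: Imidazole-promoted O-silylation of a phenol; the bulky aryl TIPS ether should survive the later amine-base and organolithium steps and falls to fluoride at the end.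

Step 2
Reactants: 3 (S)-4-benzyloxazolidin-2-one; 4 (E)-crotonic anhydride
Product: 5 (S)-4-benzyl-3-[(E)-but-2-enoyl]oxazolidin-2-one
Conditions: Et3N, LiCl, THF, rt
Reagents that add atoms: none
Why: LiCl/Et3N-mediated N-acylation of an oxazolidinone with an anhydride, which avoids strong base on the crotonyl unit.

Step 3
Reactants: 5 crotonyl imide; 2 silylated vanillin
Product: 7 syn-aldol imide (S)-4-benzyl-3-{(2S)-2-[(S)-hydroxy(3-methoxy-4-triisopropylsilyloxyphenyl)methyl]but-3-enoyl}oxazolidin-2-one, via boron dienolate 6 (not isolated)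
Conditions: Bu2BOTf, Et3N, CH2Cl2, −78 to 0 °C; 2, −78 to 0 °C; pH 7 buffer, MeOH, H2O2, 0 °C
Reagents that add atoms: none
Why: Evans syn aldol of a crotonate imide; the Z-boron dienolate 6 reacts at its α-carbon through a Zimmerman–Traxler chair on the face away from the benzyl group, which sets C3 and C4 and leaves the vinyl group whose inner carbon becomes C5.

Step 4
Reactants: 7 syn-aldol imide
Product: 8 (1S,2R)-1-(3-methoxy-4-triisopropylsilyloxyphenyl)-2-vinylpropane-1,3-diol
Conditions: LiBH4, MeOH (1 equiv), Et2O, 0 °C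
Reagents that add atoms: none
Why: Reductive cleavage of the N-acyloxazolidinone turns the imide carbonyl into the C4 hydroxymethyl group without touching the stereocentres.

Step 5
Reactants: 8 diol
Product: 9 primary TBS ether of 8 (benzylic OH free)
Conditions: TBSCl (1.05 equiv), imidazole, CH2Cl2, 0 °C
Reagents that add atoms: tert-butylchlorodimethylsilane CC(C)(C)[Si](C)(C)Cl
Why: Sterically controlled silylation of the primary over the secondary benzylic hydroxyl.

Step 6
Reactants: 10 dihydroconiferyl alcohol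
Product: 11 4-[3-(tert-butyldimethylsilyloxy)propyl]-2-methoxyphenol
Conditions: TBSCl (1.05 equiv), imidazole, CH2Cl2, 0 °C
Reagents that add atoms: tert-butylchlorodimethylsilane CC(C)(C)[Si](C)(C)Cl
Why: Under non-deprotonating imidazole conditions the primary alcohol should be silylated faster than the hindered, hydrogen-bonded guaiacol hydroxyl.

Step 7
Reactants: 12 (S)-but-3-ene-1,2-diol
Product: 13 (S)-1-(tert-butyldimethylsilyloxy)but-3-en-2-ol
Conditions: TBSCl (1.0 equiv), imidazole, CH2Cl2, 0 °C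
Reagents that add atoms: tert-butylchlorodimethylsilane CC(C)(C)[Si](C)(C)Cl
Why: Selective silylation of the primary hydroxyl of a 1,2-diol.

Step 8
Reactants: 11 phenol; 13 allylic alcohol
Product: 14 (R)-allylic aryl ether CH2=CH–CH(OAr)–CH2OTBS
Conditions: PPh3, DIAD, toluene, 0 °C to rt
Reagents that add atoms: none
Why: Mitsunobu etherification with clean SN2 inversion, which sets the aryloxy-bearing side-chain stereocentre from the chiral pool.

Step 9
Reactants: 9 homoallylic alcohol; 14 allylic aryl ether (2–3 equiv)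
Product: 15 (E)-homoallylic alcohol ArCH(OH)–CH(CH2OTBS)–CH=CH–CH(OAr')–CH2OTBS
Conditions: second-generation Hoveyda–Grubbs catalyst RuCl2(H2IMes)(=CH-C6H4-2-OiPr) (10 mol %), toluene, 60 °C, ethene purged
Reagents that add atoms: none
Why: Olefin cross metathesis of two terminal alkenes that homodimerise slowly; it should be E-selective under thermodynamic control and joins the two chiral halves without touching a stereocentre.

Step 10
Reactants: 15 (E)-homoallylic alcohol
Product: 16 all-trans 3-iodotetrahydrofuran (iodine on the future C5)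
Conditions: I2 (3 equiv), NaHCO3 (3 equiv), dry MeCN, 0 °C to rt
Reagents that add atoms: iodine II
Why: In this 5-endo-trig iodoetherification, anti addition of O and I across the E-alkene ties C1 to C5, and an envelope transition state with the aryl and CH2OTBS groups pseudo-equatorial and the iodonium anti to CH2OTBS should place the C1 side chain cis to the C4 substituent and trans to the aryl group.

Step 11
Reactants: 16 iodotetrahydrofuran
Product: 18 tetrahydrofuran-3-carboxylic acid (carboxyl carbon is the future C8), via acyl iodide 17 (not isolated)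
Conditions: CO (40 atm), Pd(PPh3)4 (5 mol %), Et3N, H2O, benzene–MeCN, hν (Xe lamp, Pyrex), rt
Reagents that add atoms: carbon monoxide [C-]#[O+]; water O
Why: In this atom-transfer radical carbonylation of a secondary iodide, the C5 radical takes up CO without expelling the β-alkoxy group and the acyl iodide is hydrolysed in place; the C5 configuration formed is of no consequence.

Step 12
Reactants: 19 1,1,2-trimethoxyethane
Product: 20 1,2-dimethoxyethene (E/Z mixture)
Conditions: TMSOTf, iPr2NEt, CH2Cl2, −20 °C to rt; distil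
Reagents that add atoms: none
Why: Silyl-triflate/amine elimination of methanol from an acetal, a general acetal-to-enol-ether conversion.

Step 13
Reactants: 18 acid; 20 1,2-dimethoxyethene (5 equiv)
Product: 23 2,3-dimethoxy-6-oxaspiro[3.4]octan-1-one (diastereomer mixture in the four-membered ring), via acid chloride 21 (not isolated), via ketene 22 (not isolated)
Conditions: 1-chloro-N,N,2-trimethylprop-1-en-1-amine, CH2Cl2, 0 °C; then 20, Et3N (slow addition), toluene, 80 °C
Reagents that add atoms: none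
Why: Neutral acid chloride formation, dehydrochlorination to the dialkylketene and thermal ketene–enol ether [2+2] cycloaddition; the symmetrical olefin removes any regiochemical question, and the new centres are all erased later.

Step 14
Reactants: 23 dimethoxycyclobutanone
Product: 24 2-methoxy-6-oxaspiro[3.4]oct-2-en-1-one (both spiro epimers)
Conditions: DBU, CH2Cl2, 0 °C, short contact; filter through silica
Reagents that add atoms: none
Why: E1cB loss of the β-methoxy group (on C6) from the only enolisable position (C7) gives the α-methoxycyclobutenone.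

Step 15
Reactants: 24 spiro 2-methoxycyclobutenone
Product: 28 7-methoxy-8-(trimethylsilyloxy)-2-oxaspiro[4.5]deca-6,8-diene, via lithium cyclobutenolate 25 (not isolated), via lithium trienolate 26 (not isolated), via lithium cyclohexadienolate 27 (not isolated)
Conditions: CH2=CHSnBu3, n-BuLi, THF, −78 °C; add 24, −78 to 0 °C (rt if needed); recool to −78 °C, TMSCl, Et3N; pentane/aq NaHCO3
Reagents that add atoms: vinyllithium [Li]C=C; chlorotrimethylsilane C[Si](C)(C)Cl
Why: Vinyllithium adds 1,2 to the strained carbonyl C8 (C6 is neopentylic and C7 bears a donor OMe, so conjugate addition is disfavoured) to give 25, whose C5–C8 bond opens in an oxyanion-accelerated conrotatory 4π process with the oxido group turning outward and the vinyl group inward, so that 26 has the Z central double bond needed for closure. Release of cyclobutene strain drives this opening, and the 3-oxidohexatriene 26 then closes by a thermally allowed disrotatory 6π electrocyclisation that forms C5–C10 and with it the six-membered carbocycle (ring size four to six), the dienolate 27 being trapped on oxygen by TMSCl. The closest known reaction type is the two-carbon ring expansion of cyclobutenones to cyclohexenones by alkenyllithium addition followed by a 4π/6π cascade. C5, the only new stereocentre, is planar in 26, so both spiro epimers of 24 converge; the C1 side chain and the C4 CH2OTBS group stand on the same face of the tetrahydrofuran ring next to C5, so C10 should bond on the opposite face, leaving C6 and the methoxy-bearing arm syn to them as in the target. The position of the methoxy group is not a selectivity issue, because C7 already belongs to the four-membered ring whereas C9–C10 come from the reagent.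

Step 16
Reactants: 28 silyl dienol ether
Product: 29 tetrasilylated 7-methoxy-2-oxaspiro[4.5]deca-6,9-dien-8-one
Conditions: Pd(OAc)2 (1.05 equiv), MeCN, rt
Reagents that add atoms: none
Why: In this Saegusa–Ito dehydrogenation the silyl enol ether is palladated at C9, and β-hydride loss from C10 installs C9=C10 under neutral conditions that spare the fragile spirodienone.

Step 17
Reactants: 29 protected dienone
Product: 30 target CNP0252711.1
Conditions: HF·pyridine, pyridine, THF, 0 °C to rt; buffered work-up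
Reagents that add atoms: none
Why: Buffered fluoride desilylation removes the three primary TBS ethers and the aryl TIPS ether; it avoids both the base that would trigger oxa-Michael addition and the strong acid that would fragment the dienone.

**Compound list**
1 | vanillin | COc1cc(C=O)ccc1O | starting material
2 | 3-methoxy-4-(triisopropylsilyloxy)benzaldehyde | COc1cc(C=O)ccc1O[Si](C(C)C)(C(C)C)C(C)C | intermediate
3 | (S)-4-benzyloxazolidin-2-one | O=C1OC[C@H](Cc2ccccc2)N1 | starting material
4 | (E)-crotonic anhydride | C/C=C/C(=O)OC(=O)/C=C/C | starting material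
5 | (S)-4-benzyl-3-[(E)-but-2-enoyl]oxazolidin-2-one | C/C=C/C(=O)N1[C@@H](Cc2ccccc2)COC1=O | intermediate
6 | Z-dibutylboron dienolate of 5 | C=C/C=C(/N1[C@@H](Cc2ccccc2)COC1=O)OB(CCCC)CCCC | intermediate
7 | syn-aldol imide | C=C[C@H](C(=O)N1[C@@H](Cc2ccccc2)COC1=O)[C@H](O)c1ccc(O[Si](C(C)C)(C(C)C)C(C)C)c(OC)c1 | intermediate
8 | (1S,2R)-1-aryl-2-vinylpropane-1,3-diol | C=C[C@H](CO)[C@H](O)c1ccc(O[Si](C(C)C)(C(C)C)C(C)C)c(OC)c1 | intermediate
9 | primary TBS ether of 8 | C=C[C@H](CO[Si](C)(C)C(C)(C)C)[C@H](O)c1ccc(O[Si](C(C)C)(C(C)C)C(C)C)c(OC)c1 | intermediate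
10 | dihydroconiferyl alcohol | COc1cc(CCCO)ccc1O | starting material
11 | 4-[3-(TBS-oxy)propyl]-2-methoxyphenol | COc1cc(CCCO[Si](C)(C)C(C)(C)C)ccc1O | intermediate
12 | (S)-but-3-ene-1,2-diol | C=C[C@@H](CO)O | starting material
13 | (S)-1-(TBS-oxy)but-3-en-2-ol | C=C[C@@H](CO[Si](C)(C)C(C)(C)C)O | intermediate
14 | (R)-allylic aryl ether | C=C[C@H](CO[Si](C)(C)C(C)(C)C)Oc1ccc(CCCO[Si](C)(C)C(C)(C)C)cc1OC | intermediate
15 | (E)-homoallylic alcohol | CC(C)(C)[Si](C)(C)OC[C@@H](/C=C/[C@H](CO[Si](C)(C)C(C)(C)C)Oc1ccc(CCCO[Si](C)(C)C(C)(C)C)cc1OC)[C@H](O)c1ccc(O[Si](C(C)C)(C(C)C)C(C)C)c(OC)c1 | intermediate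
16 | all-trans 3-iodotetrahydrofuran | I[C@H]1[C@H](CO[Si](C)(C)C(C)(C)C)[C@@H](c3ccc(O[Si](C(C)C)(C(C)C)C(C)C)c(OC)c3)O[C@@H]1[C@H](CO[Si](C)(C)C(C)(C)C)Oc4ccc(CCCO[Si](C)(C)C(C)(C)C)cc4OC | intermediate
17 | acyl iodide | O=C(I)[C@H]1[C@H](CO[Si](C)(C)C(C)(C)C)[C@@H](c3ccc(O[Si](C(C)C)(C(C)C)C(C)C)c(OC)c3)O[C@@H]1[C@H](CO[Si](C)(C)C(C)(C)C)Oc4ccc(CCCO[Si](C)(C)C(C)(C)C)cc4OC | intermediate
18 | tetrahydrofuran-3-carboxylic acid | O=C(O)[C@H]1[C@H](CO[Si](C)(C)C(C)(C)C)[C@@H](c3ccc(O[Si](C(C)C)(C(C)C)C(C)C)c(OC)c3)O[C@@H]1[C@H](CO[Si](C)(C)C(C)(C)C)Oc4ccc(CCCO[Si](C)(C)C(C)(C)C)cc4OC | intermediate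
19 | 1,1,2-trimethoxyethane | COCC(OC)OC | starting material
20 | 1,2-dimethoxyethene (E/Z) | COC=COC | intermediate
21 | acid chloride | O=C(Cl)[C@H]1[C@H](CO[Si](C)(C)C(C)(C)C)[C@@H](c3ccc(O[Si](C(C)C)(C(C)C)C(C)C)c(OC)c3)O[C@@H]1[C@H](CO[Si](C)(C)C(C)(C)C)Oc4ccc(CCCO[Si](C)(C)C(C)(C)C)cc4OC | intermediate
22 | tetrahydrofuran-3-ylidene ketene | O=C=C1[C@H](CO[Si](C)(C)C(C)(C)C)[C@@H](c3ccc(O[Si](C(C)C)(C(C)C)C(C)C)c(OC)c3)O[C@@H]1[C@H](CO[Si](C)(C)C(C)(C)C)Oc4ccc(CCCO[Si](C)(C)C(C)(C)C)cc4OC | intermediate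
23 | 2,3-dimethoxy-6-oxaspiro[3.4]octan-1-one | COC1C(OC)C2(C1=O)[C@H](CO[Si](C)(C)C(C)(C)C)[C@@H](c3ccc(O[Si](C(C)C)(C(C)C)C(C)C)c(OC)c3)O[C@@H]2[C@H](CO[Si](C)(C)C(C)(C)C)Oc4ccc(CCCO[Si](C)(C)C(C)(C)C)cc4OC | intermediate
24 | 2-methoxy-6-oxaspiro[3.4]oct-2-en-1-one | COC1=CC2(C1=O)[C@H](CO[Si](C)(C)C(C)(C)C)[C@@H](c3ccc(O[Si](C(C)C)(C(C)C)C(C)C)c(OC)c3)O[C@@H]2[C@H](CO[Si](C)(C)C(C)(C)C)Oc4ccc(CCCO[Si](C)(C)C(C)(C)C)cc4OC | intermediate
25 | lithium 1-vinylcyclobut-2-en-1-olate | [Li+].C=CC1([O-])C(OC)=CC12[C@H](CO[Si](C)(C)C(C)(C)C)[C@@H](c3ccc(O[Si](C(C)C)(C(C)C)C(C)C)c(OC)c3)O[C@@H]2[C@H](CO[Si](C)(C)C(C)(C)C)Oc4ccc(CCCO[Si](C)(C)C(C)(C)C)cc4OC | intermediate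
26 | lithium 3-oxidohexatriene (Z central double bond) | [Li+].[O-]/C(C=C)=C(OC)/C=C1[C@H](CO[Si](C)(C)C(C)(C)C)[C@@H](c3ccc(O[Si](C(C)C)(C(C)C)C(C)C)c(OC)c3)O[C@@H]1[C@H](CO[Si](C)(C)C(C)(C)C)Oc4ccc(CCCO[Si](C)(C)C(C)(C)C)cc4OC | intermediate
27 | lithium cyclohexadienolate (C10 anti, C6 syn to the C1 and C4 substituents) | [Li+].COC1=C[C@]2(CC=C1[O-])[C@H](CO[Si](C)(C)C(C)(C)C)[C@@H](c3ccc(O[Si](C(C)C)(C(C)C)C(C)C)c(OC)c3)O[C@@H]2[C@H](CO[Si](C)(C)C(C)(C)C)Oc4ccc(CCCO[Si](C)(C)C(C)(C)C)cc4OC | intermediate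
28 | 7-methoxy-8-(trimethylsilyloxy)-2-oxaspiro[4.5]deca-6,8-diene | COC1=C[C@]2(CC=C1O[Si](C)(C)C)[C@H](CO[Si](C)(C)C(C)(C)C)[C@@H](c3ccc(O[Si](C(C)C)(C(C)C)C(C)C)c(OC)c3)O[C@@H]2[C@H](CO[Si](C)(C)C(C)(C)C)Oc4ccc(CCCO[Si](C)(C)C(C)(C)C)cc4OC | intermediate
29 | tetrasilylated spirodienone | COC1=C[C@]2(C=CC1=O)[C@H](CO[Si](C)(C)C(C)(C)C)[C@@H](c3ccc(O[Si](C(C)C)(C(C)C)C(C)C)c(OC)c3)O[C@@H]2[C@H](CO[Si](C)(C)C(C)(C)C)Oc4ccc(CCCO[Si](C)(C)C(C)(C)C)cc4OC | intermediate
30 | CNP0252711.1 | COC1=C[C@]2(C=CC1=O)[C@H](CO)[C@@H](c1ccc(O)c(OC)c1)O[C@@H]2[C@H](CO)Oc1ccc(CCCO)cc1OC | target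

Total step count: 17. Longest linear sequence: 12 steps (1, 3, 4, 5, 9, 10, 11, 13, 14, 15, 16, 17).

**Steps most likely to fail**

1. **Step 15.**
   - Risk: the 6π closure onto the fully substituted C5 terminus may be slower than protonation or decomposition of the trienolate, and the facial bias at C5 may be eroded by the C3 aryl group on the other face.
   - Fallback: it sets out from 24 and replaces the pericyclic cascade by metal-mediated C–C activation, still as a four-to-six ring expansion.
   - [RhCl(CO)2]2 (monovalent rhodium, 5 mol %) under ethene (30 atm) in toluene at 110 °C should insert into the acyl C8–C5 bond, take up ethene and reductively eliminate on the open face of C5.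
   - This gives the 7-methoxy-2-oxaspiro[4.5]dec-6-en-8-one F1.
   - Kinetic deprotonation at C9 (LDA, THF, −78 °C) and TMSCl brings the route back at 28.

2. **Step 9.**
   - Risk: both alkenes are branched at the allylic carbon, so productive cross metathesis may be outrun by catalyst decay and by alkene isomerisation.

3. **Step 13.**
   - Risk: the hindered dialkylketene may form slowly, dimerise or lose the β-alkoxy group by ring opening before it meets the enol ether.
   - Fallback: it sets out from 18, comes back at 23, and uses a more electrophilic heterocumulene.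
   - The acid is converted (chloroenamine, then Me2NH) into the N,N-dimethylamide F2.
   - Tf2O and 2,4,6-collidine in CH2Cl2 give the keteniminium triflate F3.
   - F3 undergoes [2+2] cycloaddition with 20 below room temperature to the cyclobutaniminium triflate F4, and aqueous NaHCO3 hydrolysis releases 23.

**Further compounds**
F1 | step 15 | 7-methoxy-2-oxaspiro[4.5]dec-6-en-8-one (tetrasilylated) | COC1=C[C@]2(CCC1=O)[C@H](CO[Si](C)(C)C(C)(C)C)[C@@H](c3ccc(O[Si](C(C)C)(C(C)C)C(C)C)c(OC)c3)O[C@@H]2[C@H](CO[Si](C)(C)C(C)(C)C)Oc4ccc(CCCO[Si](C)(C)C(C)(C)C)cc4OC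
F2 | step 13 | N,N-dimethyl tetrahydrofuran-3-carboxamide | CN(C)C(=O)[C@H]1[C@H](CO[Si](C)(C)C(C)(C)C)[C@@H](c3ccc(O[Si](C(C)C)(C(C)C)C(C)C)c(OC)c3)O[C@@H]1[C@H](CO[Si](C)(C)C(C)(C)C)Oc4ccc(CCCO[Si](C)(C)C(C)(C)C)cc4OC
F3 | step 13 | keteniminium triflate | C[N+](C)=C=C1[C@H](CO[Si](C)(C)C(C)(C)C)[C@@H](c3ccc(O[Si](C(C)C)(C(C)C)C(C)C)c(OC)c3)O[C@@H]1[C@H](CO[Si](C)(C)C(C)(C)C)Oc4ccc(CCCO[Si](C)(C)C(C)(C)C)cc4OC.[O-]S(=O)(=O)C(F)(F)F
F4 | step 13 | cyclobutaniminium triflate | COC1C(OC)C2(C1=[N+](C)C)[C@H](CO[Si](C)(C)C(C)(C)C)[C@@H](c3ccc(O[Si](C(C)C)(C(C)C)C(C)C)c(OC)c3)O[C@@H]2[C@H](CO[Si](C)(C)C(C)(C)C)Oc4ccc(CCCO[Si](C)(C)C(C)(C)C)cc4OC.[O-]S(=O)(=O)C(F)(F)F
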